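**Strategy.** The dibenzofuran is cut into a ring B quinone monoketal and a 2-aryloxyresorcinol (rings C, F). Both are mirror-symmetric where they react (B3 = B5; C4 = C6), so one acid-promoted [3+2] union forms the B5–C6 bond and then the bond from the B4 oxygen to C1 without any regiochemical choice, giving the furan in one operation. The precursors are ketal 2 and diol 9, whose three spectator phenols (C5 and both on ring F) are tosylates so that only C6 is nucleophilic and only C1 can lose water. The freed C5 phenol later directs unmasking of B6, and the dioxin is closed bond by bond onto a ring A dialdehyde.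

Key step: step 7

**Remarks before the steps**
- Labels: rings E, A, B, C, F follow the order of the target SMILES, and ring atoms are counted in that order. Ring B and ring C atoms are written B1–B6 and C1–C6; ring A atoms are written out as "ring A position n".
- Ring A: position 1 carries the ring E ether, positions 2 and 4 hydroxyls, positions 5 and 6 the dioxin oxygens.
- Ring B: B1 and B6 carry the dioxin oxygens, B2 a hydroxyl, B3 H, B4 the furan oxygen, B5 the bond to C6.
- Ring C: C1 carries the furan oxygen, C2 the ring F ether, C3 and C5 hydroxyls, C4 H.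
- Ts = 4-methylbenzenesulfonyl. The target has no stereocentre.
- Dibenzofuran locants: in 12–15, C5 = 1, C3 = 3, C2 = 4, B2 = 7, B1 = 8, B6 = 9; from 16 on, B6 = 1, B1 = 2, B2 = 3, C2 = 6, C3 = 7, C5 = 9.
- Precursor design: a 3,5-dimethoxyphenoxy ring F would be a stronger carbon nucleophile than the sulfonylated ring C and would capture the ketal-derived cation. Ring F therefore carries two sulfonates in step 7. Tosylates are used throughout because they have no acidic α-hydrogens and tolerate the basic CuI coupling of step 5.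
- Dioxin design: the two dioxin oxygens are not equivalent (the B6 oxygen must bond to ring A position 5, the B1 oxygen to ring A position 6). They are therefore freed and bonded one after the other, not as a catechol.
- Assumption: 3-bromo-2,4-difluorobenzaldehyde (17) is taken as a catalogue compound; otherwise it is one LDA/DMF step from 2-bromo-1,3-difluorobenzene.

**Route**

Step 1
Reactants: 1 3,4,5-trimethoxyphenol
Product: 2 3,4,4,5-tetramethoxycyclohexa-2,5-dien-1-one
Conditions: PhI(OAc)2, MeOH, 0 °C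
Reagents that add atoms: methanol, SMILES CO
Why: Oxidative dearomatisation of a 4-methoxyphenol by the trivalent iodine reagent in methanol (quinone monoketal formation) traps the para carbon as the dimethyl ketal, and the symmetric substrate leaves no regiochemical choice.

Step 2
Reactants: 3 2,6-dimethoxy-1,4-benzoquinone
Product: 4 2,6-dimethoxybenzene-1,4-diol
Conditions: Na2S2O4, EtOAc/H2O, rt
Reagents that add atoms: none
Why: Na2S2O4 reduction of a benzoquinone to its hydroquinone is reliable and there is no other reducible group.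

Step 3
Reactants: 4 2,6-dimethoxybenzene-1,4-diol
Product: 5 4-hydroxy-3,5-dimethoxyphenyl 4-methylbenzenesulfonate
Conditions: TsCl (1.0 equiv), Et3N, CH2Cl2, −20 °C
Reagents that add atoms: 4-methylbenzenesulfonyl chloride, SMILES Cc1ccc(cc1)S(Cl)(=O)=O
Why: Chemoselective O-sulfonylation, because the hydroxyl at position 4 of hydroquinone 4 has two free neighbours, whereas the hydroxyl at position 1 sits between two methoxy groups and reacts far more slowly with one equivalent of TsCl.

Step 4
Reactants: 6 5-bromobenzene-1,3-diol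
Product: 7 5-bromo-1,3-phenylene bis(4-methylbenzenesulfonate)
Conditions: TsCl (2.2 equiv), Et3N, DMAP (cat.), CH2Cl2, 0 °C to rt
Reagents that add atoms: 4-methylbenzenesulfonyl chloride, SMILES Cc1ccc(cc1)S(Cl)(=O)=O
Why: Exhaustive O-sulfonylation of a resorcinol gives an electron-poor aryl bromide whose oxygens already carry the non-donating groups needed in step 7.

Step 5
Reactants: 5 4-hydroxy-3,5-dimethoxyphenyl 4-methylbenzenesulfonate; 7 5-bromo-1,3-phenylene bis(4-methylbenzenesulfonate)
Product: 8 5-[2,6-dimethoxy-4-(tosyloxy)phenoxy]-1,3-phenylene bis(4-methylbenzenesulfonate)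
Conditions: CuI (10 mol%), pyridine-2-carboxylic acid (20 mol%), K3PO4, DMSO, 90 °C
Reagents that add atoms: none
Why: Ullmann-type CuI-catalysed diaryl ether synthesis with the picolinic acid ligand accepts 2,6-disubstituted phenols and electron-poor aryl bromides, while aryl tosylates are inert to CuI and the hindered phenoxide should be slow to attack them at sulfur.

Step 6
Reactants: 8 5-[2,6-dimethoxy-4-(tosyloxy)phenoxy]-1,3-phenylene bis(4-methylbenzenesulfonate)
Product: 9 5-[2,6-dihydroxy-4-(tosyloxy)phenoxy]-1,3-phenylene bis(4-methylbenzenesulfonate)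
Conditions: BBr3, CH2Cl2, −78 °C to 0 °C; then H2O
Reagents that add atoms: none
Why: Lewis-acid cleavage of aryl methyl ethers with BBr3 removes the only two methyl groups and leaves aryl sulfonates and the diaryl ether untouched.

Step 7
Reactants: 2 3,4,4,5-tetramethoxycyclohexa-2,5-dien-1-one; 9 5-[2,6-dihydroxy-4-(tosyloxy)phenoxy]-1,3-phenylene bis(4-methylbenzenesulfonate)
Product: 12 4-[3,5-bis(tosyloxy)phenoxy]-3-hydroxy-7,8,9-trimethoxydibenzo[b,d]furan-1-yl 4-methylbenzenesulfonate, via oxocarbenium triflate 10 (not isolated), via biaryl diol 11 (not isolated)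
Conditions: 9 (1.5 equiv), slow addition of 2, CF3SO3H (20 mol%), (CF3)2CHOH/CH2Cl2, 0 °C; then 40 °C
Reagents that add atoms: none
Why: Proposed new method: CF3SO3H ionises ketal 2 to the 4-methoxy oxocarbenium ion 10, whose carbons next to the carbonyl (B3/B5) are attacked in the fluoroalcohol by C6 of diol 9 (equivalent to C4), a carbon ortho and para to the two free hydroxyls, and tautomerisation gives biaryl diol 11; protonation of 11 at C6 then makes C1 a hydroxy-oxocarbenium carbon, the B4 hydroxyl adds to it and water is lost. The closest known reaction types are the acid-promoted coupling of quinone monoketals with electron-rich arenes to 2-arylphenols, their [3+2] coupling with alkenes to dihydrobenzofurans, and the acid cyclodehydration of 2,2'-dihydroxybiaryls that contain a resorcinol ring; merging arylation and dehydration in one flask is the untested part. The furan closes in a 5-exo-trig mode, since the protonated C1=O bond lies outside the new ring. No stereocentre is formed. No choice between B3 and B5 or between C4 and C6 arises because both partners are symmetric; ring C reacts in preference to ring F because ring F carries two tosylates, and closure should occur on C1 and not C5 because the C5 tosylate cannot stabilise positive charge, so C5 has the least oxocarbenium character.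

Step 8
Reactants: 12 4-[3,5-bis(tosyloxy)phenoxy]-3-hydroxy-7,8,9-trimethoxydibenzo[b,d]furan-1-yl 4-methylbenzenesulfonate
Product: 13 4-(3,5-dihydroxyphenoxy)-7,8,9-trimethoxydibenzo[b,d]furan-1,3-diol
Conditions: KOH, MeOH/THF/H2O, Ar, 65 °C; then aq. HCl
Reagents that add atoms: none
Why: Alkaline hydrolysis of aryl sulfonates by attack at sulfur frees the C5 phenol and both ring F phenols, while methyl ethers, diaryl ether and furan are inert to hydroxide.

Step 9
Reactants: 13 4-(3,5-dihydroxyphenoxy)-7,8,9-trimethoxydibenzo[b,d]furan-1,3-diol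
Product: 15 4-(3,5-dihydroxyphenoxy)-7,8-dimethoxydibenzo[b,d]furan-1,3,9-triol, via tetrakis(dichloroboryl) ether 14 (not isolated)
Conditions: BCl3 (4.2 equiv), CH2Cl2, −78 °C to 0 °C; then H2O
Reagents that add atoms: none
Why: Neighbouring-group-directed ether cleavage with BCl3, the reaction type known for methoxy groups beside a carbonyl or hydroxyl group, is here extended across the bay: all four phenols are bound as aryloxydichloroboranes (14) so that almost no free BCl3 remains, and only the boron on the C5 oxygen has an ether oxygen within reach (the B6 methoxy oxygen, less than 3 Å away), so B6 and not the equally twisted B1 ether should be demethylated.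

Step 10
Reactants: 15 4-(3,5-dihydroxyphenoxy)-7,8-dimethoxydibenzo[b,d]furan-1,3,9-triol
Product: 16 6-(3,5-dimethoxyphenoxy)-2,3,7,9-tetramethoxydibenzo[b,d]furan-1-ol
Conditions: MeI (4.1 equiv), K2CO3, acetone, rt
Reagents that add atoms: iodomethane, SMILES CI
Why: Williamson methylation under weak-base control should alkylate the three open phenols (C3 and two on ring F) and then, as in a 2,2'-biphenol whose hydrogen-bonded monoanion is alkylated only once, the less hindered C5 oxygen of the bay pair, leaving the B6 hydroxyl that is wedged between the B1 methoxy group and the bay.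

Step 11
Reactants: 17 3-bromo-2,4-difluorobenzaldehyde
Product: 18 2-(3-bromo-2,4-difluorophenyl)-1,3-dioxolane
Conditions: HOCH2CH2OH, TsOH (cat.), toluene, reflux, azeotropic removal of water
Reagents that add atoms: ethane-1,2-diol, SMILES OCCO
Why: Acid-catalysed acetalisation masks the aldehyde against the amide base of step 12.

Step 12
Reactants: 18 2-(3-bromo-2,4-difluorophenyl)-1,3-dioxolane
Product: 21 5-bromo-4,6-difluorobenzene-1,3-dicarbaldehyde, via aryllithium 19 (not isolated), via formyl acetal 20 (not isolated)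
Conditions: LDA, THF, −78 °C; DMF, −78 °C to 0 °C; then 2 M HCl, rt
Reagents that add atoms: N,N-dimethylformamide, SMILES CN(C)C=O
Why: Fluorine-directed ortho-lithiation with LDA removes the only proton ortho to fluorine, DMF formylates the aryllithium (Bouveault formylation) at −78 °C before benzyne formation can set in, and the acidic work-up hydrolyses the dioxolane to the symmetric dialdehyde.

Step 13
Reactants: 21 5-bromo-4,6-difluorobenzene-1,3-dicarbaldehyde; 22 3,5-dimethoxyphenol
Product: 23 5-bromo-4-(3,5-dimethoxyphenoxy)-6-fluorobenzene-1,3-dicarbaldehyde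
Conditions: 22 (1.0 equiv), K2CO3, MeCN, 0 °C to rt
Reagents that add atoms: none
Why: Nucleophilic aromatic substitution (SNAr) at one of two equivalent fluorides, each ortho to one formyl group and para to the other, and the aryloxy group that enters donates into both formyl groups and so slows a second substitution.

Step 14
Reactants: 16 6-(3,5-dimethoxyphenoxy)-2,3,7,9-tetramethoxydibenzo[b,d]furan-1-ol; 23 5-bromo-4-(3,5-dimethoxyphenoxy)-6-fluorobenzene-1,3-dicarbaldehyde
Product: 24 5-bromo-4-(3,5-dimethoxyphenoxy)-6-{[6-(3,5-dimethoxyphenoxy)-2,3,7,9-tetramethoxydibenzo[b,d]furan-1-yl]oxy}benzene-1,3-dicarbaldehyde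
Conditions: Cs2CO3, DMF, 60 °C
Reagents that add atoms: none
Why: SNAr of the single free phenoxide of 16 (the B6 oxygen) at the remaining doubly activated fluoride (ring A position 5), where fluoride is a far better nucleofuge than the aryloxy group at ring A position 1, fixes the bond from the B6 oxygen to ring A position 5 while B1 is still a methyl ether, so no Smiles rearrangement can exchange the two dioxin oxygens.

Step 15
Reactants: 24 5-bromo-4-(3,5-dimethoxyphenoxy)-6-{[6-(3,5-dimethoxyphenoxy)-2,3,7,9-tetramethoxydibenzo[b,d]furan-1-yl]oxy}benzene-1,3-dicarbaldehyde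
Product: 26 5-bromo-4-(3,5-dimethoxyphenoxy)-6-{[6-(3,5-dimethoxyphenoxy)-2,3,7,9-tetramethoxydibenzo[b,d]furan-1-yl]oxy}benzene-1,3-diol, via bis-formate 25 (not isolated)
Conditions: mCPBA, CH2Cl2, 0 °C to rt; then K2CO3, MeOH, rt
Reagents that add atoms: 3-chloroperoxybenzoic acid, SMILES OOC(=O)c1cccc(Cl)c1
Why: Double Dakin-type Baeyer–Villiger oxidation, in which each formyl group is ortho to one aryloxy group and para to another so that the aryl group migrates, gives formates that mild methanolysis converts into the phenols at ring A positions 2 and 4 without touching the aryl bromide or the ethers.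

Step 16
Reactants: 26 5-bromo-4-(3,5-dimethoxyphenoxy)-6-{[6-(3,5-dimethoxyphenoxy)-2,3,7,9-tetramethoxydibenzo[b,d]furan-1-yl]oxy}benzene-1,3-diol
Product: 27 1-[2-bromo-3-(3,5-dimethoxyphenoxy)-4,6-dimethoxyphenoxy]-6-(3,5-dimethoxyphenoxy)-2,3,7,9-tetramethoxydibenzo[b,d]furan
Conditions: MeI, K2CO3, DMF, rt
Reagents that add atoms: iodomethane, SMILES CI
Why: Williamson methylation of the two new phenols protects the electron-rich ring A for the BCl3 and CuI steps and leaves no acidic proton.

Step 17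
Reactants: 27 1-[2-bromo-3-(3,5-dimethoxyphenoxy)-4,6-dimethoxyphenoxy]-6-(3,5-dimethoxyphenoxy)-2,3,7,9-tetramethoxydibenzo[b,d]furan
Product: 28 1-[2-bromo-3-(3,5-dimethoxyphenoxy)-4,6-dimethoxyphenoxy]-6-(3,5-dimethoxyphenoxy)-3,7,9-trimethoxydibenzo[b,d]furan-2-ol
Conditions: BCl3 (2 equiv), CH2Cl2, −78 °C to 0 °C; then H2O
Reagents that add atoms: none
Why: Selective BCl3 cleavage of a sterically compressed methyl ether, because B1 is now the only methoxy group flanked by two oxygen substituents (the B2 methoxy group and the B6 aryl ether) and is twisted out of conjugation, whereas every other methoxy group has a free ortho position.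

Step 18
Reactants: 28 1-[2-bromo-3-(3,5-dimethoxyphenoxy)-4,6-dimethoxyphenoxy]-6-(3,5-dimethoxyphenoxy)-3,7,9-trimethoxydibenzo[b,d]furan-2-ol
Product: 29 phlorofucofuroeckol A nona-O-methyl ether
Conditions: CuI (20 mol%), 2,2,6,6-tetramethylheptane-3,5-dione (40 mol%), Cs2CO3, NMP, 120 °C
Reagents that add atoms: none
Why: Intramolecular Ullmann etherification, in which the B1 phenoxide and the bromide at ring A position 6 are held ortho to the existing diaryl ether bridge from the B6 oxygen, closes the six-membered dioxin ring in the only possible orientation, and the electron-rich ring A excludes any SNAr or Smiles pathway.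

Step 19
Reactants: 29 phlorofucofuroeckol A nona-O-methyl ether
Product: 30 phlorofucofuroeckol A
Conditions: BBr3 (excess), CH2Cl2, −78 °C to rt; then H2O
Reagents that add atoms: none
Why: Exhaustive Lewis-acid demethylation with BBr3 should cleave all nine aryl methyl ethers while the diaryl ether, dibenzofuran and dibenzodioxin C–O bonds are stable, and the achiral target has no stereocentre to lose.

**Compound list**

1 | 3,4,5-trimethoxyphenol | COc1cc(O)cc(OC)c1OC | starting material
2 | 3,4,4,5-tetramethoxycyclohexa-2,5-dien-1-one | COC1=CC(=O)C=C(OC)C1(OC)OC | intermediate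
3 | 2,6-dimethoxy-1,4-benzoquinone | COC1=CC(=O)C=C(OC)C1=O | starting material
4 | 2,6-dimethoxybenzene-1,4-diol | COc1cc(O)cc(OC)c1O | intermediate
5 | 4-hydroxy-3,5-dimethoxyphenyl 4-methylbenzenesulfonate | COc1cc(OS(=O)(=O)c2ccc(C)cc2)cc(OC)c1O | intermediate
6 | 5-bromobenzene-1,3-diol | Oc1cc(O)cc(Br)c1 | starting material
7 | 5-bromo-1,3-phenylene bis(4-methylbenzenesulfonate) | Cc1ccc(cc1)S(=O)(=O)Oc1cc(Br)cc(OS(=O)(=O)c2ccc(C)cc2)c1 | intermediate
8 | 5-[2,6-dimethoxy-4-(tosyloxy)phenoxy]-1,3-phenylene bis(4-methylbenzenesulfonate) | COc1cc(OS(=O)(=O)c2ccc(C)cc2)cc(OC)c1Oc1cc(OS(=O)(=O)c2ccc(C)cc2)cc(OS(=O)(=O)c2ccc(C)cc2)c1 | intermediate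
9 | 5-[2,6-dihydroxy-4-(tosyloxy)phenoxy]-1,3-phenylene bis(4-methylbenzenesulfonate) (rings C and F) | Oc1cc(OS(=O)(=O)c2ccc(C)cc2)cc(O)c1Oc1cc(OS(=O)(=O)c2ccc(C)cc2)cc(OS(=O)(=O)c2ccc(C)cc2)c1 | intermediate
10 | (2,6-dimethoxy-4-oxocyclohexa-2,5-dien-1-ylidene)(methyl)oxonium trifluoromethanesulfonate | COC1=CC(=O)C=C(OC)C1=[O+]C.[O-]S(=O)(=O)C(F)(F)F | intermediate
11 | 5-[2,6-dihydroxy-3-(6-hydroxy-2,3,4-trimethoxyphenyl)-4-(tosyloxy)phenoxy]-1,3-phenylene bis(4-methylbenzenesulfonate) | COc1cc(O)c(-c2c(O)c(Oc3cc(OS(=O)(=O)c4ccc(C)cc4)cc(OS(=O)(=O)c4ccc(C)cc4)c3)c(O)cc2OS(=O)(=O)c2ccc(C)cc2)c(OC)c1OC | intermediate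
12 | 4-[3,5-bis(tosyloxy)phenoxy]-3-hydroxy-7,8,9-trimethoxydibenzo[b,d]furan-1-yl 4-methylbenzenesulfonate | COc1cc2oc3c(Oc4cc(OS(=O)(=O)c5ccc(C)cc5)cc(OS(=O)(=O)c5ccc(C)cc5)c4)c(O)cc(OS(=O)(=O)c4ccc(C)cc4)c3c2c(OC)c1OC | intermediate
13 | 4-(3,5-dihydroxyphenoxy)-7,8,9-trimethoxydibenzo[b,d]furan-1,3-diol | COc1cc2oc3c(Oc4cc(O)cc(O)c4)c(O)cc(O)c3c2c(OC)c1OC | intermediate
14 | tetrakis(dichloroboryl) ether of 13 | COc1cc2oc3c(Oc4cc(OB(Cl)Cl)cc(OB(Cl)Cl)c4)c(OB(Cl)Cl)cc(OB(Cl)Cl)c3c2c(OC)c1OC | intermediate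
15 | 4-(3,5-dihydroxyphenoxy)-7,8-dimethoxydibenzo[b,d]furan-1,3,9-triol | COc1cc2oc3c(Oc4cc(O)cc(O)c4)c(O)cc(O)c3c2c(O)c1OC | intermediate
16 | 6-(3,5-dimethoxyphenoxy)-2,3,7,9-tetramethoxydibenzo[b,d]furan-1-ol | COc1cc2oc3c(Oc4cc(OC)cc(OC)c4)c(OC)cc(OC)c3c2c(O)c1OC | intermediate
17 | 3-bromo-2,4-difluorobenzaldehyde | O=Cc1ccc(F)c(Br)c1F | starting material
18 | 2-(3-bromo-2,4-difluorophenyl)-1,3-dioxolane | Fc1ccc(C2OCCO2)c(F)c1Br | intermediate
19 | [3-bromo-5-(1,3-dioxolan-2-yl)-2,4-difluorophenyl]lithium | [Li]c1cc(C2OCCO2)c(F)c(Br)c1F | intermediate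
20 | 3-bromo-5-(1,3-dioxolan-2-yl)-2,4-difluorobenzaldehyde | O=Cc1cc(C2OCCO2)c(F)c(Br)c1F | intermediate
21 | 5-bromo-4,6-difluorobenzene-1,3-dicarbaldehyde | O=Cc1cc(C=O)c(F)c(Br)c1F | intermediate
22 | 3,5-dimethoxyphenol | COc1cc(O)cc(OC)c1 | starting material
23 | 5-bromo-4-(3,5-dimethoxyphenoxy)-6-fluorobenzene-1,3-dicarbaldehyde (rings E and A) | COc1cc(OC)cc(Oc2c(C=O)cc(C=O)c(F)c2Br)c1 | intermediate
24 | 5-bromo-4-(3,5-dimethoxyphenoxy)-6-{[6-(3,5-dimethoxyphenoxy)-2,3,7,9-tetramethoxydibenzo[b,d]furan-1-yl]oxy}benzene-1,3-dicarbaldehyde | COc1cc2oc3c(Oc4cc(OC)cc(OC)c4)c(OC)cc(OC)c3c2c(Oc2c(C=O)cc(C=O)c(Oc3cc(OC)cc(OC)c3)c2Br)c1OC | intermediate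
25 | 5-bromo-4-(3,5-dimethoxyphenoxy)-6-{[6-(3,5-dimethoxyphenoxy)-2,3,7,9-tetramethoxydibenzo[b,d]furan-1-yl]oxy}-1,3-phenylene diformate | COc1cc2oc3c(Oc4cc(OC)cc(OC)c4)c(OC)cc(OC)c3c2c(Oc2c(OC=O)cc(OC=O)c(Oc3cc(OC)cc(OC)c3)c2Br)c1OC | intermediate
26 | 5-bromo-4-(3,5-dimethoxyphenoxy)-6-{[6-(3,5-dimethoxyphenoxy)-2,3,7,9-tetramethoxydibenzo[b,d]furan-1-yl]oxy}benzene-1,3-diol | COc1cc2oc3c(Oc4cc(OC)cc(OC)c4)c(OC)cc(OC)c3c2c(Oc2c(O)cc(O)c(Oc3cc(OC)cc(OC)c3)c2Br)c1OC | intermediate
27 | 1-[2-bromo-3-(3,5-dimethoxyphenoxy)-4,6-dimethoxyphenoxy]-6-(3,5-dimethoxyphenoxy)-2,3,7,9-tetramethoxydibenzo[b,d]furan | COc1cc2oc3c(Oc4cc(OC)cc(OC)c4)c(OC)cc(OC)c3c2c(Oc2c(OC)cc(OC)c(Oc3cc(OC)cc(OC)c3)c2Br)c1OC | intermediate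
28 | 1-[2-bromo-3-(3,5-dimethoxyphenoxy)-4,6-dimethoxyphenoxy]-6-(3,5-dimethoxyphenoxy)-3,7,9-trimethoxydibenzo[b,d]furan-2-ol | COc1cc2oc3c(Oc4cc(OC)cc(OC)c4)c(OC)cc(OC)c3c2c(Oc2c(OC)cc(OC)c(Oc3cc(OC)cc(OC)c3)c2Br)c1O | intermediate
29 | phlorofucofuroeckol A nona-O-methyl ether | COc1cc(OC)cc(Oc2c(OC)cc(OC)c3c2Oc2c(OC)cc4oc5c(Oc6cc(OC)cc(OC)c6)c(OC)cc(OC)c5c4c2O3)c1 | intermediate
30 | phlorofucofuroeckol A | Oc1cc(O)cc(Oc2c(O)cc(O)c3c2Oc2c(O)cc4oc5c(Oc6cc(O)cc(O)c6)c(O)cc(O)c5c4c2O3)c1 | target

**Step count.** Total: 19 steps. Longest linear sequence: 14 steps (2, 3, 5, 6, 7, 8, 9, 10, 14, 15, 16, 17, 18, 19).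

**Steps most likely to fail**

1. Step 7 (key step, proposed new method). What may go wrong: capture of cation 10 at a phenol oxygen instead of carbon, loss of its methyl group to give the quinone, further arylation of the electron-rich product at B3, or stalling at biaryl 11 without dehydration. The fallback uses known chemistry, sets out from diol 9 and comes back to the route at 12, and it reverses the order of bond formation (oxygen first, then carbon). Chan–Lam coupling of 9, used in excess so that only one of its two equivalent hydroxyls reacts, with commercial (3,4,5-trimethoxyphenyl)boronic acid (Cu(OAc)2, pyridine, 4 Å molecular sieves, CH2Cl2, air, rt) should give the diaryl ether F1, in which the C1 oxygen is bonded to B4. Dehydrogenative ring closure of this diaryl ether (Pd(OAc)2 cat., K2CO3, pivalic acid, air, 110 °C), the known route from diaryl ethers to dibenzofurans, then forms the B5–C6 bond and gives 12. On ring C only C6 carries a hydrogen ortho to the new ether oxygen, and B3 and B5 are equivalent, so the symmetry argument of the main route still holds.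

2. Step 9. What may go wrong: loss of site selectivity, either by relay of boron from the new B6 borate to the neighbouring B1 ether or by intermolecular cleavage of the twisted B1 ether. The fallback sets out from 12, before detosylation, and uses strain-driven acylative ether cleavage, the reaction type known from colchicine, where acetyl chloride and SnCl4 replace the methyl ether next to the biaryl bond by an acetate. AcCl, SnCl4, CH2Cl2, 0 °C should convert the B6 methoxy group, pressed between the B1 methoxy group and the bay tosylate, into an acetate and acetylate the C3 hydroxyl, giving the diacetate F2. KOH in MeOH/THF then removes acetates and tosylates together, and the route is rejoined at 15.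

3. Step 10. What may go wrong: over-alkylation at the B6 phenol, or alkylation of the bay pair at the wrong oxygen. The fallback sets out from 15 and replaces alkylation by sterically controlled sulfonylation. TsCl (4.2 equiv), Et3N, CH2Cl2, 0 °C should leave only the doubly flanked B6 hydroxyl free (tetratosylate F3). SNAr with 23 (Cs2CO3, DMF) gives the dialdehyde F4. mCPBA gives the bis-formate F5, and KOH in MeOH/THF hydrolyses formates and tosylates in one operation to the hexaol F6. Exhaustive methylation (MeI, K2CO3, DMF) returns to the route at 27.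

**Further compounds**

F1 | step 7 | 5-[2-hydroxy-4-(tosyloxy)-6-(3,4,5-trimethoxyphenoxy)phenoxy]-1,3-phenylene bis(4-methylbenzenesulfonate) | COc1cc(Oc2cc(OS(=O)(=O)c3ccc(C)cc3)cc(O)c2Oc2cc(OS(=O)(=O)c3ccc(C)cc3)cc(OS(=O)(=O)c3ccc(C)cc3)c2)cc(OC)c1OC
F2 | step 9 | 4-[3,5-bis(tosyloxy)phenoxy]-7,8-dimethoxy-1-(tosyloxy)dibenzo[b,d]furan-3,9-diyl diacetate | COc1cc2oc3c(Oc4cc(OS(=O)(=O)c5ccc(C)cc5)cc(OS(=O)(=O)c5ccc(C)cc5)c4)c(OC(C)=O)cc(OS(=O)(=O)c4ccc(C)cc4)c3c2c(OC(C)=O)c1OC
F3 | step 10 | 4-[3,5-bis(tosyloxy)phenoxy]-9-hydroxy-7,8-dimethoxydibenzo[b,d]furan-1,3-diyl bis(4-methylbenzenesulfonate) | COc1cc2oc3c(Oc4cc(OS(=O)(=O)c5ccc(C)cc5)cc(OS(=O)(=O)c5ccc(C)cc5)c4)c(OS(=O)(=O)c4ccc(C)cc4)cc(OS(=O)(=O)c4ccc(C)cc4)c3c2c(O)c1OC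
F4 | step 10 | 5-bromo-4-(3,5-dimethoxyphenoxy)-6-({6-[3,5-bis(tosyloxy)phenoxy]-2,3-dimethoxy-7,9-bis(tosyloxy)dibenzo[b,d]furan-1-yl}oxy)benzene-1,3-dicarbaldehyde | COc1cc2oc3c(Oc4cc(OS(=O)(=O)c5ccc(C)cc5)cc(OS(=O)(=O)c5ccc(C)cc5)c4)c(OS(=O)(=O)c4ccc(C)cc4)cc(OS(=O)(=O)c4ccc(C)cc4)c3c2c(Oc2c(C=O)cc(C=O)c(Oc3cc(OC)cc(OC)c3)c2Br)c1OC
F5 | step 10 | 5-bromo-4-(3,5-dimethoxyphenoxy)-6-({6-[3,5-bis(tosyloxy)phenoxy]-2,3-dimethoxy-7,9-bis(tosyloxy)dibenzo[b,d]furan-1-yl}oxy)-1,3-phenylene diformate | COc1cc2oc3c(Oc4cc(OS(=O)(=O)c5ccc(C)cc5)cc(OS(=O)(=O)c5ccc(C)cc5)c4)c(OS(=O)(=O)c4ccc(C)cc4)cc(OS(=O)(=O)c4ccc(C)cc4)c3c2c(Oc2c(OC=O)cc(OC=O)c(Oc3cc(OC)cc(OC)c3)c2Br)c1OC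
F6 | step 10 | 5-bromo-4-(3,5-dimethoxyphenoxy)-6-{[6-(3,5-dihydroxyphenoxy)-7,9-dihydroxy-2,3-dimethoxydibenzo[b,d]furan-1-yl]oxy}benzene-1,3-diol | COc1cc2oc3c(Oc4cc(O)cc(O)c4)c(O)cc(O)c3c2c(Oc2c(O)cc(O)c(Oc3cc(OC)cc(OC)c3)c2Br)c1OC
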